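**Retrosynthetic overview**
1. Target ⇒ removal of an aryl silyl ether ⇒ acylation of a 10α allylic alcohol (tigloyl chloride) and of a 6α alcohol (4-silyloxybenzoic acid); the tertiary C4–OH stays free throughout.
2. 10α-OH ⇐ Luche reduction of a C10 enone; C8=C9 ⇐ Saegusa–Ito dehydrogenation of the C10 ketone (C1 is quaternary, so only one enolisation direction); 6α-OH ⇐ chelation-controlled 1,3-syn reduction of a C6 ketone through the C4–OH.
3. Seven-membered ring (formed last) ⇐ periodate cleavage of the C6–C10 bond of a cyclobutane-1,2-diol flanked by two five-membered rings; C4 carbinol ⇐ exo addition of iPrCeCl2 to the cyclopentanone.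
4. Cyclobutane (formed second, on the preformed five-membered enone) ⇐ new enantioselective [2+2] photocycloaddition of 3-methylcyclopent-2-en-1-one with 4-methyl-1,2-bis(trimethylsilyloxy)cyclopentene; it makes C1–C10 and C5–C6, sets C1, C5 and the cis ring fusion, and brings in all three oxygens.
5. The enediol ether ⇐ acyloin condensation of dimethyl 3-methylglutarate.

Assumption and numbering: the SMILES is read as (1R,4R,5S,6R,10S) in daucane numbering (C1 = methyl-bearing ring-fusion carbon, C2/C3 = CH2, C4 = isopropyl carbinol, C5 = ring-fusion CH, C6 = aroyloxy carbon, C7 = CH2, C8 = methyl-bearing alkene carbon, C9 = alkene CH, C10 = tigloyloxy carbon). This is a cis-fused hydroazulene with 1-Me, 5-H, 6-H, 10-H and the isopropyl on one face (β) and the three oxygens on the other (α). This numbering is used for all bicyclic compounds.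

**Route**

Step 1
Reactants: 1 dimethyl 3-methylpentanedioate (dimethyl 3-methylglutarate)
Product: 2 4-methyl-1,2-bis(trimethylsilyloxy)cyclopent-1-ene
Conditions: Na (4.2 equiv), TMSCl (4.5 equiv), toluene, reflux
Reagents that add atoms: chlorotrimethylsilane, C[Si](C)(C)Cl
Why: Rühlmann acyloin condensation, in which TMSCl traps the enediolate and the methoxide so the five-membered bis-silyl enediol ether forms cleanly; the methyl-bearing carbon is not a lasting stereocentre (it becomes sp2 C8 in step 8).

Step 2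
Reactants: 2 4-methyl-1,2-bis(trimethylsilyloxy)cyclopent-1-ene; 3 3-methylcyclopent-2-en-1-one
Product: 4 (1R,2R,6S,7S)-1,4-dimethyl-2,6-bis(trimethylsilyloxy)tricyclo[5.3.0.0^{2,6}]decan-8-one (cis-anti-cis; both 4-methyl epimers)
Conditions: AlBr3-activated oxazaborolidine from bis(3,5-dimethylphenyl)(pyrrolidin-2-yl)methanol and 2,4,6-trifluorophenylboronic acid (50 mol%, the catalyst enantiomer that leads to the (1R,7S) series), 2,6-di-tert-butylpyridine (10 mol%), enediol ether in threefold excess, CH2Cl2, −75 °C, hν (366 nm)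
Reagents that add atoms: none
Why: Proposed new method: a chiral-Lewis-acid-controlled crossed [2+2] photocycloaddition of a β-alkyl cyclopentenone with a tetrasubstituted bis-silyl enediol ether, a 1:1 addition in which every atom of both partners ends up in the product (the excess alkene only speeds trapping of the excited enone and is recovered unchanged); the AlBr3-activated oxazaborolidine binds the enone carbonyl and shifts its ππ* band to longer wavelength, so that at 366 nm essentially only the bound enone is excited, and its aryl groups shield one enantiotopic face; the alkene therefore bonds first at the β-carbon (C1) from the open face and the triplet 1,4-biradical closes C5–C6, which sets C1 (methyl β) and C5 (H β) in one absolute sense and necessarily cis (a cyclopentenone cannot carry a trans-fused cyclobutane); the dark Mukaiyama–Michael pathway is suppressed because it would have to join a quaternary to a fully substituted carbon at −75 °C, and the hindered pyridine removes traces of HBr that would cleave the silyl enol ether; whichever catalyst enantiomer gives the (1R,7S) series is used, and the first run shows the sense of induction; the closest known reaction types are the oxazaborolidine–AlBr3-catalysed enantioselective [2+2] photocycloaddition of cyclohex-2-enones with simple alkenes and the uncatalysed photocycloaddition of cyclopentenones with 1,2-bis(trimethylsilyloxy)cycloalkenes.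

Step 3
Reactants: 4 (1R,2R,6S,7S)-1,4-dimethyl-2,6-bis(trimethylsilyloxy)tricyclo[5.3.0.0^{2,6}]decan-8-one
Product: 5 (1R,2R,6S,7R,8R)-1,4-dimethyl-8-(propan-2-yl)-2,6-bis(trimethylsilyloxy)tricyclo[5.3.0.0^{2,6}]decan-8-ol
Conditions: iPrMgCl, CeCl3, THF, −78 → 0 °C
Reagents that add atoms: isopropylmagnesium chloride, CC(C)[Mg]Cl
Why: Imamoto organocerium 1,2-addition, which suppresses enolisation and β-hydride reduction of the hindered cyclopentanone; the nucleophile enters from the exo (β) face of the bicyclo[3.2.0]heptanone, anti to the cyclobutane and its silyloxy group, so the new carbinol centre (daucane C4) carries the isopropyl β and OH α.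

Step 4
Reactants: 5 (1R,2R,6S,7R,8R)-1,4-dimethyl-8-(propan-2-yl)-2,6-bis(trimethylsilyloxy)tricyclo[5.3.0.0^{2,6}]decan-8-ol
Product: 7 (1R,4R,5R)-4-hydroxydaucane-6,10-dione (cis-fused 5βH; 4α-OH; C8 epimers), via triol 6 (not isolated)
Conditions: K2CO3 (0.2 equiv), MeOH, 23 °C; AcOH quench, concentrate; then NaIO4, THF–H2O (pH 7 phosphate), 0 → 23 °C
Reagents that add atoms: none
Why: methanolysis of the two tertiary TMS ethers, then Malaprade glycol cleavage of the cis-cyclobutane-1,2-diol, breaks the C6–C10 bond with strain release and merges the four- and five-membered rings into the seven-membered ring; C1, C4 and C5 are untouched, so the cis fusion is kept, and the neutral pH avoids retro-aldol or C5 epimerisation of the β-hydroxy ketone.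

Step 5
Reactants: 7 (1R,4R,5R)-4-hydroxydaucane-6,10-dione
Product: 9 (1R,4R,5S,6R)-4,6-dihydroxydaucan-10-one (4α,6α-diol; C8 epimers), via boron chelate 8 (not isolated)
Conditions: Et2BOMe, THF–MeOH (4:1), −78 °C; then NaBH4, −78 °C; AcOH, then MeOH co-evaporation
Reagents that add atoms: none
Why: Narasaka–Prasad 1,3-syn reduction, in which the C4 borinate chelates and activates only the β-carbonyl (C6), leaving the hindered C10 ketone alone, and external hydride attacks the chelate from the β face (anti to the cyclopentane, isopropyl pseudo-equatorial), giving 6α-OH syn to 4α-OH.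

Step 6
Reactants: 10 4-hydroxybenzoic acid
Product: 12 4-(triisopropylsilyloxy)benzoic acid, via bis-silyl ester 11 (not isolated)
Conditions: TIPSCl (2.2 equiv), imidazole, DMF, 23 °C; then AcOH–THF–H2O, 23 °C
Reagents that add atoms: chlorotriisopropylsilane, CC(C)[Si](Cl)(C(C)C)C(C)C
Why: silylation of both acidic OH groups followed by selective hydrolysis of the labile silyl ester leaves the robust aryl TIPS ether; no stereocentre is involved.

Step 7
Reactants: 9 (1R,4R,5S,6R)-4,6-dihydroxydaucan-10-one; 12 4-(triisopropylsilyloxy)benzoic acid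
Product: 13 (1R,4R,5S,6R)-4-hydroxy-10-oxodaucan-6-yl 4-(triisopropylsilyloxy)benzoate
Conditions: DCC, DMAP, CH2Cl2, 0 → 23 °C
Reagents that add atoms: none
Why: Steglich esterification, in which only the secondary C6–OH reacts (the tertiary C4–OH is inert) and the C6–O bond is not broken, so its configuration is retained.

Step 8
Reactants: 13 (1R,4R,5S,6R)-4-hydroxy-10-oxodaucan-6-yl 4-(triisopropylsilyloxy)benzoate
Product: 16 (1R,4R,5S,6R)-4-hydroxy-10-oxodauc-8-en-6-yl 4-(triisopropylsilyloxy)benzoate, via silyl enol ether 14 (not isolated), via silylated enone 15 (not isolated)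
Conditions: TMSOTf, Et3N, CH2Cl2, 0 °C; then Pd(OAc)2 (1.1 equiv), MeCN, 23 °C; then PPTS, MeOH, 23 °C
Reagents that add atoms: none
Why: Saegusa–Ito oxidation, in which soft enolisation of the C10 ketone can only go toward C9 because C1 is quaternary and Pd(OAc)2 then gives the C8=C9 enone (both C8 epimers converge, no new stereocentre); the TMS ether formed on C4 is removed by mild methanolysis.

Step 9
Reactants: 16 (1R,4R,5S,6R)-4-hydroxy-10-oxodauc-8-en-6-yl 4-(triisopropylsilyloxy)benzoate
Product: 17 (1R,4R,5S,6R,10S)-4,10-dihydroxydauc-8-en-6-yl 4-(triisopropylsilyloxy)benzoate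
Conditions: NaBH4, CeCl3·7H2O, MeOH, −78 °C
Reagents that add atoms: none
Why: Luche 1,2-reduction of the enone, in which hydride is expected from the convex β face, anti to the five-membered ring that covers the α face of the cis-fused bicycle, which gives the 10α-alcohol (10S).

Step 10
Reactants: 17 (1R,4R,5S,6R,10S)-4,10-dihydroxydauc-8-en-6-yl 4-(triisopropylsilyloxy)benzoate; 18 (E)-2-methylbut-2-enoyl chloride (tigloyl chloride)
Product: 19 (1R,4R,5S,6R,10S)-4-hydroxy-10-[(E)-2-methylbut-2-enoyloxy]dauc-8-en-6-yl 4-(triisopropylsilyloxy)benzoate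
Conditions: pyridine, DMAP (0.2 equiv), CH2Cl2, 0 → 35 °C
Reagents that add atoms: none
Why: DMAP-catalysed acylation of the secondary allylic alcohol with the acid chloride, using pyridine rather than a trialkylamine to avoid vinylketene formation and deconjugation of the tiglate; the tertiary C4–OH does not react and C10 keeps its configuration.

Step 11
Reactants: 19 (1R,4R,5S,6R,10S)-4-hydroxy-10-[(E)-2-methylbut-2-enoyloxy]dauc-8-en-6-yl 4-(triisopropylsilyloxy)benzoate
Product: 20 (1R,4R,5S,6R,10S)-4-hydroxy-10-[(E)-2-methylbut-2-enoyloxy]dauc-8-en-6-yl 4-hydroxybenzoate (CNP0273650.13)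
Conditions: TBAF, AcOH, THF, 0 °C
Reagents that add atoms: none
Why: fluoride cleavage of the aryl silyl ether, buffered with AcOH so that neither ester nor the allylic C10–O bond is touched; no stereocentre is affected.

**Compound list**
1 | dimethyl 3-methylpentanedioate | COC(=O)CC(C)CC(=O)OC | starting material
2 | 4-methyl-1,2-bis(trimethylsilyloxy)cyclopent-1-ene | CC1CC(O[Si](C)(C)C)=C(O[Si](C)(C)C)C1 | intermediate
3 | 3-methylcyclopent-2-en-1-one | CC1=CC(=O)CC1 | starting material
4 | (1R,2R,6S,7S)-1,4-dimethyl-2,6-bis(trimethylsilyloxy)tricyclo[5.3.0.0^{2,6}]decan-8-one (cis-anti-cis; 4-methyl epimers) | O=C1CC[C@]2(C)[C@H]1[C@@]3(O[Si](C)(C)C)CC(C)C[C@@]23O[Si](C)(C)C | intermediate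
5 | (1R,2R,6S,7R,8R)-1,4-dimethyl-8-(propan-2-yl)-2,6-bis(trimethylsilyloxy)tricyclo[5.3.0.0^{2,6}]decan-8-ol | CC(C)[C@]1(O)CC[C@]2(C)[C@H]1[C@@]3(O[Si](C)(C)C)CC(C)C[C@@]23O[Si](C)(C)C | intermediate
6 | (1R,2R,6S,7R,8R)-1,4-dimethyl-8-(propan-2-yl)tricyclo[5.3.0.0^{2,6}]decane-2,6,8-triol | CC(C)[C@]1(O)CC[C@]2(C)[C@H]1[C@@]3(O)CC(C)C[C@@]23O | intermediate (not isolated)
7 | (1R,4R,5R)-4-hydroxydaucane-6,10-dione (cis-fused; 4α-OH, 4β-isopropyl, 1β-Me, 5β-H; C8 epimers) | CC(C)[C@]1(O)CC[C@]2(C)[C@H]1C(=O)CC(C)CC2=O | intermediate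
8 | (1R,4R,5R)-4-(diethylboryloxy)daucane-6,10-dione (boron chelated by the C6 carbonyl) | CC(C)[C@]1(OB(CC)CC)CC[C@]2(C)[C@H]1C(=O)CC(C)CC2=O | intermediate (not isolated)
9 | (1R,4R,5S,6R)-4,6-dihydroxydaucan-10-one (4α,6α-diol; C8 epimers) | CC(C)[C@]1(O)CC[C@]2(C)[C@H]1[C@H](O)CC(C)CC2=O | intermediate
10 | 4-hydroxybenzoic acid | OC(=O)c1ccc(O)cc1 | starting material
11 | triisopropylsilyl 4-(triisopropylsilyloxy)benzoate | CC(C)[Si](OC(=O)c1ccc(O[Si](C(C)C)(C(C)C)C(C)C)cc1)(C(C)C)C(C)C | intermediate (not isolated)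
12 | 4-(triisopropylsilyloxy)benzoic acid | OC(=O)c1ccc(O[Si](C(C)C)(C(C)C)C(C)C)cc1 | intermediate
13 | (1R,4R,5S,6R)-4-hydroxy-10-oxodaucan-6-yl 4-(triisopropylsilyloxy)benzoate (C8 epimers) | CC(C)[C@]1(O)CC[C@]2(C)[C@H]1[C@H](OC(=O)c3ccc(O[Si](C(C)C)(C(C)C)C(C)C)cc3)CC(C)CC2=O | intermediate
14 | (1R,4R,5S,6R)-4,10-bis(trimethylsilyloxy)dauc-9-en-6-yl 4-(triisopropylsilyloxy)benzoate | CC(C)[C@]1(O[Si](C)(C)C)CC[C@]2(C)[C@H]1[C@H](OC(=O)c3ccc(O[Si](C(C)C)(C(C)C)C(C)C)cc3)CC(C)C=C2O[Si](C)(C)C | intermediate (not isolated)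
15 | (1R,4R,5S,6R)-10-oxo-4-(trimethylsilyloxy)dauc-8-en-6-yl 4-(triisopropylsilyloxy)benzoate | CC(C)[C@]1(O[Si](C)(C)C)CC[C@]2(C)[C@H]1[C@H](OC(=O)c3ccc(O[Si](C(C)C)(C(C)C)C(C)C)cc3)CC(C)=CC2=O | intermediate (not isolated)
16 | (1R,4R,5S,6R)-4-hydroxy-10-oxodauc-8-en-6-yl 4-(triisopropylsilyloxy)benzoate | CC(C)[C@]1(O)CC[C@]2(C)[C@H]1[C@H](OC(=O)c3ccc(O[Si](C(C)C)(C(C)C)C(C)C)cc3)CC(C)=CC2=O | intermediate
17 | (1R,4R,5S,6R,10S)-4,10-dihydroxydauc-8-en-6-yl 4-(triisopropylsilyloxy)benzoate | CC(C)[C@]1(O)CC[C@]2(C)[C@H]1[C@H](OC(=O)c3ccc(O[Si](C(C)C)(C(C)C)C(C)C)cc3)CC(C)=C[C@@H]2O | intermediate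
18 | (E)-2-methylbut-2-enoyl chloride (tigloyl chloride) | C/C=C(\C)C(Cl)=O | starting material
19 | (1R,4R,5S,6R,10S)-4-hydroxy-10-[(E)-2-methylbut-2-enoyloxy]dauc-8-en-6-yl 4-(triisopropylsilyloxy)benzoate | C/C=C(\C)C(=O)O[C@H]1C=C(C)C[C@@H](OC(=O)c2ccc(O[Si](C(C)C)(C(C)C)C(C)C)cc2)[C@@H]2[C@@]1(C)CC[C@@]2(O)C(C)C | intermediate
20 | (1R,4R,5S,6R,10S)-4-hydroxy-10-[(E)-2-methylbut-2-enoyloxy]dauc-8-en-6-yl 4-hydroxybenzoate | C/C=C(\C)C(=O)O[C@H]1C=C(C)C[C@@H](OC(=O)c2ccc(O)cc2)[C@@H]2[C@@]1(C)CC[C@@]2(O)C(C)C | target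

**Step count and risks**

Total step count: 11. Longest linear sequence: 10 steps (1 → 2 → 4 → 5 → 7 → 9 → 13 → 16 → 17 → 19 → 20); step 6 is a one-step side branch.

The three steps most likely to fail:

Step 2 (the proposed new photocycloaddition). The risks are low enantioselectivity with a five-membered enone and loss of the silyl enol ether to the Lewis acid. The fallback uses known chemistry, sets out from 2 and 3 and comes back at 4. Uncatalysed irradiation (Pyrex, 350 nm, hexane, −20 °C) gives 4 as a racemate together with its mirror image, the (1S,2S,6R,7R)-ketone ent-4 F1. Lithiated (S)-N,S-dimethyl-S-phenylsulfoximine (n-BuLi, THF, −78 °C) then adds to the ketone from the exo face to give two diastereomers, the β-hydroxysulfoximine of 4 F2 and the β-hydroxysulfoximine of ent-4 F3, which are separated on silica gel. Heating F2 in toluene at 110 °C expels the sulfoximine and returns enantiopure 4 (Johnson resolution of ketones).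

Step 5 (chelation-controlled reduction). The risks are incomplete chelation by the tertiary C4–OH, which would erode the C6/C10 and facial selectivity, and retro-aldol of 7. The fallback sets out from 7 and comes back at 13. Both ketones are reduced without chelation (NaBH4, MeOH, −20 °C, hydride from the convex β face at C6) to the (1R,4R,5S,6R)-daucane-4,6,10-triol F4, whose C10 configuration does not matter. The less hindered C6–OH (the C10–OH is neopentylic) is esterified with 12 (1.05 equiv, DCC, DMAP) to the (1R,4R,5S,6R)-4,10-dihydroxydaucan-6-yl 4-(triisopropylsilyloxy)benzoate F5. Dess–Martin periodinane then oxidises the C10 alcohol back to the ketone, which is 13.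

Step 9 (Luche reduction). Facial selectivity is the least certain point of the route: the C1 methyl lies on the β face next to C10 and may steer hydride to the α face, giving the 10β-alcohol. The fallback sets out from 16 and comes back at 17. Substrate control is replaced by catalyst control: (R)-1-methyl-3,3-diphenyltetrahydro-1H,3H-pyrrolo[1,2-c][1,3,2]oxazaborole (the (R)-methyl-CBS catalyst) with catecholborane in toluene at −78 °C. The quaternary C1 side acts as the large group and hydride is delivered to the β face. This fallback makes no new compound, F0.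

**Further compounds**
F1 | step 2 | (1S,2S,6R,7R)-1,4-dimethyl-2,6-bis(trimethylsilyloxy)tricyclo[5.3.0.0^{2,6}]decan-8-one (ent-4) | O=C1CC[C@@]2(C)[C@@H]1[C@]3(O[Si](C)(C)C)CC(C)C[C@]23O[Si](C)(C)C
F2 | step 2 | β-hydroxysulfoximine of 4: exo adduct with (S)-N,S-dimethyl-S-phenylsulfoximine, 8-hydroxy-8-[(S)-(N-methyl-S-phenylsulfonimidoyl)methyl] derivative | c1ccccc1[S@](=O)(=NC)C[C@]2(O)CC[C@]3(C)[C@H]2[C@@]4(O[Si](C)(C)C)CC(C)C[C@@]34O[Si](C)(C)C
F3 | step 2 | β-hydroxysulfoximine of ent-4 (diastereomer of F2, same (S)-sulfur) | c1ccccc1[S@](=O)(=NC)C[C@@]2(O)CC[C@@]3(C)[C@@H]2[C@]4(O[Si](C)(C)C)CC(C)C[C@]34O[Si](C)(C)C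
F4 | step 5 | (1R,4R,5S,6R)-daucane-4,6,10-triol (C8 and C10 epimers) | CC(C)[C@]1(O)CC[C@]2(C)[C@H]1[C@H](O)CC(C)CC2O
F5 | step 5 | (1R,4R,5S,6R)-4,10-dihydroxydaucan-6-yl 4-(triisopropylsilyloxy)benzoate (C8 and C10 epimers) | CC(C)[C@]1(O)CC[C@]2(C)[C@H]1[C@H](OC(=O)c3ccc(O[Si](C(C)C)(C(C)C)C(C)C)cc3)CC(C)CC2O
F0 | step 9 | none | none
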